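## The problem

The target is a flavanolignan. A (2S)-5,7-dihydroxyflavanone (ring A the phloroglucinol ring, ring C the dihydropyranone, ring B the 3',5'-dimethoxyphenyl ring) is joined through its ring B oxygen O4' to C8'' of a 1-(4-hydroxyphenyl)propane-1,3-diol chain. Ring construction is limited to ring C; the demanding bond is the secondary alkyl aryl ether O4'–C8'', which sits between two ortho methoxy groups and next to a benzylic carbinol. There are three stereocentres: C2 (S) in ring C and the threo pair C7'' (R) and C8'' (R) in the chain. C2 lies six bonds from C8'' across the flat ring B and cannot steer the chain. C8'' can bias C7'' by 1,2-induction, but nothing in the molecule biases C8'', so the chain centres need either an outside source of chirality or a separation. Three features forbid rough treatment: the flavanone opens by retro-oxa-Michael reaction under base and loses C2, the p-hydroxybenzylic carbinol at C7'' ionises in acid and is prone to hydrogenolysis, and the three phenols are oxidisable. The feature that opens a short way in is that O4' is flanked by the methoxy groups on C3' and C5' and is para to the substituted C1', so its phenoxyl radical can form a lasting bond only at oxygen. The chain C7''(OH)–C8''(O)–C9''H2OH on a 4-hydroxyphenyl ring is in turn the hydrate of a p-hydroxycinnamyl alcohol joined at its central carbon, the 8-O-4 pattern of lignin-type coupling.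

## Retrosynthesis

**15 to 11 and 13.** The first cut removes the O4'–C8'' bond and the C7''–OH bond of 15 together. Read backwards, loss of the C7'' hydroxyl gives the p-quinone methide 14, and homolysis of its ether bond gives the phenoxyl radicals of the flavanone triol 11 and of p-coumaryl alcohol 13. The neighbouring ionic cuts (displacement at C8'' by the hindered phenoxide, or a Mitsunobu etherification) would need the ring A phenols, the C9'' alcohol and the C7'' carbinol masked, and then unmasked on a product that tolerates base, acid and hydrogenolysis poorly. The radical cut needs no protecting group and ends at the target. The gain is large: 11 has one stereocentre and 13 has none. The forward reaction must oxidise the 4'-OH in the presence of the ring A phenols, favour cross-coupling over dimerisation of 13, and hydrate 14 at C7''. It does not control C8'' and controls C7'' only weakly, so 15 has to be separated from its three side-chain diastereomers; that is the accepted price of this cut. Material with the right C8'' but the wrong C7'' is not lost in principle, because dilute acid re-ionises the p-hydroxybenzylic carbinol toward 14 and lets it be hydrated again.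

**11 to 10.** The three phenols of 11 are traced back to the benzyl ethers of 10. Benzyl is chosen because it leaves under neutral hydrogenolysis, which does not touch C2. This deprotection also falls before the side chain exists, so the C7'' carbinol never meets hydrogen or acid.

**10 to 4 and 9.** The C2–C1' bond is cut to give the chromone 4 and the arylboronic acid 9. Closing ring C instead by oxa-Michael addition of the ring A phenol onto an open-chain enone would give racemic material. The conjugate addition sets C2 under catalyst control from two flat, achiral partners. The demand is that an electron-rich chromone accept an electron-rich aryl group with high enantioselectivity.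

**4 to 2 to 1.** Chromone 4 is cut at O1–C2 and C2–C3. The C2 carbon comes from a formamide acetal that condenses with the acetyl group of 2 to give the enaminone 3, and acid then closes ring C. Compound 2 comes from 1 by benzylation of two of its three hydroxyls. The third, hydrogen-bonded to the carbonyl, is the one that must stay free for ring closure, so the natural selectivity serves the plan.

**9 to 6 to 5.** The boronic acid 9 comes from the bromide 6 by bromine–lithium exchange (7) and trapping with a borate ester (8). Compound 6 is the benzyl ether of the commercial phenol 5.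

**13 to 12.** Compound 13 oligomerises on storage, so it is made shortly before use by hydride reduction of the commercial ester 12.

## Roads not taken

**Alternative 1: carbenoid C–H insertion closes ring C.**
- **Cut:** the C2–C3 bond of ring C.
- **Forward key step:** the diazoketone A2 carries a diazoacetyl group on ring A ortho to the O–CH2–aryl ether of ring B. A chiral dirhodium tetracarboxylate of the Rh2(O2CR)4 type (divalent rhodium) turns it into a carbenoid that inserts into the O–CH2 C–H bond and gives the bis-silylated flavanone A1.
- **Merits:** the chain is brought in as a stereodefined acetonide, so C7'' and C8'' are secure, and C2 is set by the catalyst.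
- **Weak points for this target:**
  - Insertion must form a six-membered ring. It competes with attack of the carbenoid on the ether oxygen, followed by a Stevens-type benzyl shift to a benzofuranone, and with addition to the electron-rich rings.
  - Enantioselectivity in chromanone-forming insertions of diazoketones is modest.
  - A2 requires a hindered 2,4,6-trioxygenated aroyl unit.
  - A1 still carries silyl ethers, an acetonide and a benzyl ether, to be removed from a molecule that dislikes base, acid and hydrogenolysis.
- **Comparison:** this road is clearly better in side-chain stereocontrol. The chosen plan sets against it about half the step count, no deprotection after the chain is attached, and a key reaction whose type is established on 2,6-dimethoxyphenols. The key step of this alternative is itself uncertain in chemoselectivity and in enantioselectivity.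

**Alternative 2: Claisen cyclisation builds ring A last.**
- **Cut:** the C4a–C5 bond of ring A.
- **Forward key step:** in the dihydropyranone A4, the ring carbon next to the carbonyl on the enol ether side attacks the methyl ester of the side chain (Dieckmann-type Claisen condensation). Enolisation then gives the free 5,7-dihydroxyflavanone A3.
- **Merits:** ring A appears unprotected, which saves its protecting groups. The logic mirrors polyketide biosynthesis, and the chain is again a stereodefined acetonide.
- **Weak points for this target:**
  - The attacking carbon is only weakly nucleophilic. The base needed for it deprotonates first the doubly activated methylene of the keto ester and the CH2 next to the ring carbonyl.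
  - Deprotonation next to the ring carbonyl opens ring C by β-elimination of O1 and destroys C2.
  - The keto ester chain can cyclise in other aldol modes.
  - A4 is a long synthesis in its own right.
- **Comparison:** this road controls all three centres on paper, which the chosen plan does not. The chosen plan sets against it a flavanone made by a precedented catalytic asymmetric reaction, no exposure of C2 to strong base, and a far shorter sequence.

**Alternative 3: aryne annulation of a β-hydroxy ester.**
- **Cut:** O1–C8a and C4–C4a.
- **Forward key step:** the alkoxide of the (S)-β-hydroxy ester A6 adds to the aryne A7 at the carbon remote from the flanking benzyloxy group. The aryl anion left next to that benzyloxy group attacks the ester and closes ring C, giving the dibenzyl flavanone A5.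
- **Merits:** it is convergent. C2 comes from a reliable asymmetric synthesis of A6 and its C–O bond is never broken. The alkoxy group of A7 steers the regiochemistry, and the chain is stereodefined.
- **Weak points for this target:**
  - The alkoxide of A6 can undergo retro-aldol cleavage or elimination to the cinnamate.
  - The aryl anion can be quenched by the acidic CH2 of the ester faster than it acylates, which leaves an open aryl ether.
  - Secondary alkoxides are mediocre partners for arynes.
  - A5 still needs hydrogenolysis and acetonide removal.
- **Comparison:** this is the strongest of the three and is superior to the chosen plan in stereocontrol at C7'' and C8''. The chosen plan sets against it brevity, a protecting-group-free last step and a key step of known type, and pays with a separation of isomers. The stereocontrolled fallback for the key step reaches the same compound A5 by a conjugate addition in place of the aryne step.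

Key step: step 8

Remark: atoms are numbered as in flavanones (O1 to C4 in ring C, C5 to C8 in ring A, primed atoms in ring B) and C7'' to C9'' in the chain. In step 5 the (R)-ligand is assumed to give (2S), by analogy with the sense this catalyst shows with other β-substituted cyclic enones; the antipodal ligand is used if the first run shows otherwise.

## Steps

Step 1
Reactants: 1 2,4,6-trihydroxyacetophenone
Product: 2 1-[2,4-bis(benzyloxy)-6-hydroxyphenyl]ethan-1-one
Conditions: BnBr (2.05 equiv), K2CO3, DMF, 0 to 20 °C
Reagents that add atoms: benzyl bromide, BrCc1ccccc1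
Why: Williamson ether synthesis; after the para hydroxyl and one ortho hydroxyl have reacted, the remaining ortho hydroxyl is locked in a hydrogen bond to the acetyl carbonyl and is the least nucleophilic, so limiting the halide to two equivalents should stop at 2.

Step 2
Reactants: 2 1-[2,4-bis(benzyloxy)-6-hydroxyphenyl]ethan-1-one
Product: 4 5,7-bis(benzyloxy)-4H-chromen-4-one, via enaminone 3 (not isolated)
Conditions: Me2NCH(OMe)2, toluene, 100 °C; evaporate; then 2 M HCl, CH2Cl2, 40 °C
Reagents that add atoms: N,N-dimethylformamide dimethyl acetal, COC(OC)N(C)C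
Why: Condensation of the methyl ketone with the formamide acetal gives the enaminone 3; acid then promotes intramolecular oxa-Michael addition of the free phenol and loss of dimethylamine, the standard enaminone route to chromones unsubstituted at C2 and C3.

Step 3
Reactants: 5 4-bromo-2,6-dimethoxyphenol
Product: 6 2-(benzyloxy)-5-bromo-1,3-dimethoxybenzene
Conditions: BnBr, K2CO3, DMF, 60 °C
Reagents that add atoms: benzyl bromide, BrCc1ccccc1
Why: Williamson ether synthesis on the only hydroxyl; warming compensates for the two flanking methoxy groups.

Step 4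
Reactants: 6 2-(benzyloxy)-5-bromo-1,3-dimethoxybenzene
Product: 9 [4-(benzyloxy)-3,5-dimethoxyphenyl]boronic acid, via aryllithium 7 (not isolated), via lithium triisopropoxyborate 8 (not isolated)
Conditions: n-BuLi, THF, −78 °C; B(O-i-Pr)3, −78 to 20 °C; 1 M HCl
Reagents that add atoms: triisopropyl borate, CC(C)OB(OC(C)C)OC(C)C; water, O
Why: Bromine–lithium exchange is faster than any ortho-lithiation at −78 °C; the aryllithium 7 adds to the borate ester to give the ate complex 8, which is hydrolysed to the boronic acid on acidic work-up.

Step 5
Reactants: 4 5,7-bis(benzyloxy)-4H-chromen-4-one; 9 [4-(benzyloxy)-3,5-dimethoxyphenyl]boronic acid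
Product: 10 (2S)-5,7-bis(benzyloxy)-2-[4-(benzyloxy)-3,5-dimethoxyphenyl]chroman-4-one
Conditions: Pd(OCOCF3)2 (divalent palladium, 5 mol %), (R)-4-tert-butyl-2-(pyridin-2-yl)-4,5-dihydrooxazole (6 mol %), NH4PF6 (30 mol %), H2O (5 equiv), ClCH2CH2Cl, 60 °C
Reagents that add atoms: none
Why: Palladium-catalysed asymmetric conjugate addition of an arylboronic acid to a chromone: transmetalation gives an arylpalladium species, the C2=C3 bond inserts with the aryl group going to C2 on the face selected by the chiral pyridine-oxazoline ligand, and water protonates the palladium enolate; the ligand is the only source of the C2 configuration.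

Step 6
Reactants: 10 (2S)-5,7-bis(benzyloxy)-2-[4-(benzyloxy)-3,5-dimethoxyphenyl]chroman-4-one
Product: 11 (2S)-5,7-dihydroxy-2-(4-hydroxy-3,5-dimethoxyphenyl)chroman-4-one
Conditions: H2 (1 atm), 10% Pd/C, EtOAc–MeOH, 20 °C, stopped after uptake of 3 equiv
Reagents that add atoms: none
Why: Hydrogenolysis of aryl benzyl ethers is faster than reduction of the hydrogen-bonded aryl ketone or cleavage of the C2–O1 bond; the medium is neutral, so C2 should keep its configuration.

Step 7
Reactants: 12 methyl (2E)-3-(4-hydroxyphenyl)prop-2-enoate
Product: 13 4-[(1E)-3-hydroxyprop-1-en-1-yl]phenol (p-coumaryl alcohol)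
Conditions: i-Bu2AlH (4 equiv), toluene–THF, −78 to 0 °C; aq. KNaC4H4O6
Reagents that add atoms: none
Why: 1,2-reduction of an α,β-unsaturated ester by the aluminium hydride to the allylic alcohol with retention of the E double bond; the first equivalent is consumed by the phenol, and the neutral tartrate work-up spares the acid-sensitive product, which is used at once.

Step 8
Reactants: 11 (2S)-5,7-dihydroxy-2-(4-hydroxy-3,5-dimethoxyphenyl)chroman-4-one; 13 4-[(1E)-3-hydroxyprop-1-en-1-yl]phenol
Product: 15 (2S)-5,7-dihydroxy-2-[4-{[(1R,2R)-1,3-dihydroxy-1-(4-hydroxyphenyl)propan-2-yl]oxy}-3,5-dimethoxyphenyl]chroman-4-one, via quinone methide 14 (not isolated)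
Conditions: Ag2O (monovalent silver, 1.1 equiv per 13), 11 (3 equiv), acetone–CH2Cl2, 20 °C, dark, 13 added over 4 h; filter; then THF–H2O, NaOAc/AcOH buffer pH 5, 20 °C; preparative reversed-phase HPLC, then HPLC on a chiral stationary phase
Reagents that add atoms: water, O
Why: Ag2O takes one electron and one proton from the 4'-OH of 11 and from the phenol of 13; the radical of 11 is long-lived because its ortho carbons bear methoxy groups and its para carbon bears C2, the radical of 13 has high spin density at C8'', and the two combine O4'–C8'' to the p-quinone methide 14. Water then adds to C7'' of 14, restores the aromatic ring and forms the C7''–OH bond. The closest known reaction type is the lignin-type dehydrogenative 8-O-4 cross-coupling of p-hydroxycinnamyl alcohols with 2,6-dimethoxyphenols followed by hydration of the quinone methide, which is not stereoselective. No ring is closed. C8'' is created in the radical combination without any controlling element, since C2 is six bonds away across ring B, so both configurations are expected in similar amounts. C7'' is created in the hydration under 1,2-induction from C8'' alone, which with 2,6-dimethoxyaryl ethers is expected to lean toward erythro, so the threo (7''R,8''R) isomer 15 should be a minor component that is isolated by the two chromatographic stages and assigned by its C7''–C8'' coupling pattern and chiroptical data. Chemoselectivity for the 4'-OH over the ring A phenols rests on ring A being deactivated by the C4 carbonyl with 5-OH hydrogen-bonded to it, and O- over C-coupling on ring B rests on the two methoxy groups. Cross-coupling over dimerisation of 13 is secured by the long life of the ring B radical, the excess of 11 (recovered) and the slow addition of 13.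

## Compound list

1 | 2,4,6-trihydroxyacetophenone | CC(=O)c1c(O)cc(O)cc1O | starting material
2 | 1-[2,4-bis(benzyloxy)-6-hydroxyphenyl]ethan-1-one | CC(=O)c1c(O)cc(OCc2ccccc2)cc1OCc1ccccc1 | intermediate
3 | (2E)-1-[2,4-bis(benzyloxy)-6-hydroxyphenyl]-3-(dimethylamino)prop-2-en-1-one | CN(C)/C=C/C(=O)c1c(O)cc(OCc2ccccc2)cc1OCc1ccccc1 | intermediate
4 | 5,7-bis(benzyloxy)-4H-chromen-4-one | O=c1ccoc2cc(OCc3ccccc3)cc(OCc3ccccc3)c12 | intermediate
5 | 4-bromo-2,6-dimethoxyphenol | COc1cc(Br)cc(OC)c1O | starting material
6 | 2-(benzyloxy)-5-bromo-1,3-dimethoxybenzene | COc1cc(Br)cc(OC)c1OCc1ccccc1 | intermediate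
7 | [4-(benzyloxy)-3,5-dimethoxyphenyl]lithium | [Li]c1cc(OC)c(OCc2ccccc2)c(OC)c1 | intermediate
8 | lithium [4-(benzyloxy)-3,5-dimethoxyphenyl]tri(propan-2-yloxy)borate | [Li+].CC(C)O[B-](OC(C)C)(OC(C)C)c1cc(OC)c(OCc2ccccc2)c(OC)c1 | intermediate
9 | [4-(benzyloxy)-3,5-dimethoxyphenyl]boronic acid | OB(O)c1cc(OC)c(OCc2ccccc2)c(OC)c1 | intermediate
10 | (2S)-5,7-bis(benzyloxy)-2-[4-(benzyloxy)-3,5-dimethoxyphenyl]chroman-4-one | COc1cc([C@@H]2CC(=O)c3c(OCc4ccccc4)cc(OCc4ccccc4)cc3O2)cc(OC)c1OCc1ccccc1 | intermediate
11 | (2S)-5,7-dihydroxy-2-(4-hydroxy-3,5-dimethoxyphenyl)chroman-4-one | COc1cc([C@@H]2CC(=O)c3c(O)cc(O)cc3O2)cc(OC)c1O | intermediate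
12 | methyl (2E)-3-(4-hydroxyphenyl)prop-2-enoate | COC(=O)/C=C/c1ccc(O)cc1 | starting material
13 | 4-[(1E)-3-hydroxyprop-1-en-1-yl]phenol (p-coumaryl alcohol) | OC/C=C/c1ccc(O)cc1 | intermediate
14 | (2S)-5,7-dihydroxy-2-[4-{[3-hydroxy-1-(4-oxocyclohexa-2,5-dien-1-ylidene)propan-2-yl]oxy}-3,5-dimethoxyphenyl]chroman-4-one, both C8'' epimers | COc1cc([C@@H]2CC(=O)c3c(O)cc(O)cc3O2)cc(OC)c1OC(CO)C=C1C=CC(=O)C=C1 | intermediate
15 | (2S)-5,7-dihydroxy-2-[4-{[(1R,2R)-1,3-dihydroxy-1-(4-hydroxyphenyl)propan-2-yl]oxy}-3,5-dimethoxyphenyl]chroman-4-one | COc1cc([C@@H]2CC(=O)c3c(O)cc(O)cc3O2)cc(OC)c1O[C@H](CO)[C@H](O)c1ccc(O)cc1 | target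

## Step count and least certain steps

Total: 8 steps. Longest linear sequence: 5 steps (steps 1, 2, 5, 6, 8, or equally steps 3, 4, 5, 6, 8).

**Step 8 (key step).**
- **What may go wrong:**
  - Coupling on both faces at C8'' and an erythro-leaning hydration at C7'' leave the wanted isomer a minor share. With no control at C8'', the ceiling for 15 is half of the threo fraction.
  - The radical of 13 may self-couple.
  - The ring B phenoxyl radical may disproportionate with loss of the C2 hydrogen, which dehydrogenates ring C at C2–C3.
  - The excess ring A phenol may add to the quinone methide before water does.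
  - Isomers that differ only at centres remote from C2 may not resolve fully on chromatography.
- **Fallback:** a stereocontrolled construction of the chain before ring C, setting out from 5 (and using 4) and returning at 15.
  - Phenol 5 is alkylated with ClCH2CO2H in aqueous NaOH to give 2-(4-bromo-2,6-dimethoxyphenoxy)acetic acid F1.
  - F1 is converted through its pivalic mixed anhydride (t-BuCOCl, Et3N, LiCl) with (4S)-4-benzyl-1,3-oxazolidin-2-one into the N-acyl oxazolidinone F2.
  - An Evans syn aldol reaction of F2 (Bu2BOTf, i-Pr2NEt, CH2Cl2, −78 °C) with commercial 4-(benzyloxy)benzaldehyde should give the syn aldol adduct F3. The auxiliary fixes both chain centres in the threo (7''R,8''R) sense.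
  - LiBH4 removes the auxiliary reductively and gives the (1R,2R)-diol F4, which is protected with 2,2-dimethoxypropane and pyridinium tosylate as the acetonide bromide F5.
  - Bromine–lithium exchange, B(O-i-Pr)3 and a buffered NH4Cl work-up give the acetonide boronic acid F6.
  - F6 is added to chromone 4 under the conditions of step 5 to give the protected flavanone F7 (the same compound as A5).
  - Aqueous AcOH in THF frees the tribenzyl diol F8 while the chain phenol is still benzylated, and hydrogenolysis over 10% Pd/C then gives 15.

**Step 5.**
- **What may go wrong:** insertion of the electron-rich chromone may be slow, so that protodeboronation of 9 outruns the addition. Enantioselectivity may be incomplete, or the sense of induction may be opposite to the one assumed.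
- **Fallback:** from 2, returning at 10. Claisen–Schmidt condensation of 2 with commercial 4-(benzyloxy)-3,5-dimethoxybenzaldehyde (KOH, EtOH) gives the chalcone F9. Cyclisation with NaOAc in refluxing EtOH gives the racemic flavanone F10. Preparative chromatography on a chiral stationary phase delivers the (2S) enantiomer 10.

**Step 6.**
- **What may go wrong:** reduction may continue past debenzylation, either by hydrogenolysis of the benzylic C2–O1 bond (opening of ring C) or by reduction of the C4 carbonyl.
- **Fallback:** from 10, returning at 11. Lewis-acid debenzylation with BCl3 and pentamethylbenzene as cation scavenger in CH2Cl2 at −78 °C replaces hydrogen. The methyl ethers should survive at this temperature. This detour makes no compound outside the list (F0).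

**Step 7.**
- **What may go wrong:** aluminium phenoxide aggregates may stall the reduction, some conjugate reduction may occur, and 13 may oligomerise under acid during work-up or storage.
- **Fallback:** from 12, returning at 13. The phenol is silylated (t-BuMe2SiCl, imidazole) to the silyl ether ester F11. Reduction with i-Bu2AlH gives the silyl ether alcohol F12. Bu4NF then releases 13 under non-acidic conditions just before step 8.

## Further compounds

F1 | step 8 | 2-(4-bromo-2,6-dimethoxyphenoxy)acetic acid | COc1cc(Br)cc(OC)c1OCC(=O)O
F2 | step 8 | (4S)-4-benzyl-3-[2-(4-bromo-2,6-dimethoxyphenoxy)acetyl]-1,3-oxazolidin-2-one | COc1cc(Br)cc(OC)c1OCC(=O)N1[C@@H](Cc2ccccc2)COC1=O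
F3 | step 8 | (4S)-4-benzyl-3-[(2S,3R)-3-[4-(benzyloxy)phenyl]-2-(4-bromo-2,6-dimethoxyphenoxy)-3-hydroxypropanoyl]-1,3-oxazolidin-2-one | COc1cc(Br)cc(OC)c1O[C@H](C(=O)N1[C@@H](Cc2ccccc2)COC1=O)[C@H](O)c1ccc(OCc2ccccc2)cc1
F4 | step 8 | (1R,2R)-1-[4-(benzyloxy)phenyl]-2-(4-bromo-2,6-dimethoxyphenoxy)propane-1,3-diol | COc1cc(Br)cc(OC)c1O[C@H](CO)[C@H](O)c1ccc(OCc2ccccc2)cc1
F5 | step 8 | (4R,5R)-4-[4-(benzyloxy)phenyl]-5-(4-bromo-2,6-dimethoxyphenoxy)-2,2-dimethyl-1,3-dioxane | COc1cc(Br)cc(OC)c1O[C@@H]1COC(C)(C)O[C@@H]1c1ccc(OCc2ccccc2)cc1
F6 | step 8 | [4-({(4R,5R)-4-[4-(benzyloxy)phenyl]-2,2-dimethyl-1,3-dioxan-5-yl}oxy)-3,5-dimethoxyphenyl]boronic acid | COc1cc(B(O)O)cc(OC)c1O[C@@H]1COC(C)(C)O[C@@H]1c1ccc(OCc2ccccc2)cc1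
F7 | step 8 | (2S)-5,7-bis(benzyloxy)-2-[4-({(4R,5R)-4-[4-(benzyloxy)phenyl]-2,2-dimethyl-1,3-dioxan-5-yl}oxy)-3,5-dimethoxyphenyl]chroman-4-one | COc1cc([C@@H]2CC(=O)c3c(OCc4ccccc4)cc(OCc4ccccc4)cc3O2)cc(OC)c1O[C@@H]1COC(C)(C)O[C@@H]1c1ccc(OCc2ccccc2)cc1
F8 | step 8 | (2S)-5,7-bis(benzyloxy)-2-[4-({(1R,2R)-1-[4-(benzyloxy)phenyl]-1,3-dihydroxypropan-2-yl}oxy)-3,5-dimethoxyphenyl]chroman-4-one | COc1cc([C@@H]2CC(=O)c3c(OCc4ccccc4)cc(OCc4ccccc4)cc3O2)cc(OC)c1O[C@H](CO)[C@H](O)c1ccc(OCc2ccccc2)cc1
F9 | step 5 | (2E)-1-[2,4-bis(benzyloxy)-6-hydroxyphenyl]-3-[4-(benzyloxy)-3,5-dimethoxyphenyl]prop-2-en-1-one | COc1cc(/C=C/C(=O)c2c(O)cc(OCc3ccccc3)cc2OCc2ccccc2)cc(OC)c1OCc1ccccc1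
F10 | step 5 | racemic 5,7-bis(benzyloxy)-2-[4-(benzyloxy)-3,5-dimethoxyphenyl]chroman-4-one | COc1cc(C2CC(=O)c3c(OCc4ccccc4)cc(OCc4ccccc4)cc3O2)cc(OC)c1OCc1ccccc1
F0 | step 6 | none | none
F11 | step 7 | methyl (2E)-3-{4-[(tert-butyldimethylsilyl)oxy]phenyl}prop-2-enoate | COC(=O)/C=C/c1ccc(O[Si](C)(C)C(C)(C)C)cc1
F12 | step 7 | (2E)-3-{4-[(tert-butyldimethylsilyl)oxy]phenyl}prop-2-en-1-ol | OC/C=C/c1ccc(O[Si](C)(C)C(C)(C)C)cc1
A1 | alternative 1 | (2S)-2-[4-({(4R,5R)-4-[4-(benzyloxy)phenyl]-2,2-dimethyl-1,3-dioxan-5-yl}oxy)-3,5-dimethoxyphenyl]-5,7-bis[(triisopropylsilyl)oxy]chroman-4-one | COc1cc([C@@H]2CC(=O)c3c(O[Si](C(C)C)(C(C)C)C(C)C)cc(O[Si](C(C)C)(C(C)C)C(C)C)cc3O2)cc(OC)c1O[C@@H]1COC(C)(C)O[C@@H]1c1ccc(OCc2ccccc2)cc1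
A2 | alternative 1 | 2-diazo-1-{2-[(4-{[(4R,5R)-4-[4-(benzyloxy)phenyl]-2,2-dimethyl-1,3-dioxan-5-yl]oxy}-3,5-dimethoxybenzyl)oxy]-4,6-bis[(triisopropylsilyl)oxy]phenyl}ethan-1-one | COc1cc(COc2cc(O[Si](C(C)C)(C(C)C)C(C)C)cc(O[Si](C(C)C)(C(C)C)C(C)C)c2C(=O)C=[N+]=[N-])cc(OC)c1O[C@@H]1COC(C)(C)O[C@@H]1c1ccc(OCc2ccccc2)cc1
A3 | alternative 2 | (2S)-2-[4-({(4R,5R)-4-[4-(benzyloxy)phenyl]-2,2-dimethyl-1,3-dioxan-5-yl}oxy)-3,5-dimethoxyphenyl]-5,7-dihydroxychroman-4-one | COc1cc([C@@H]2CC(=O)c3c(O)cc(O)cc3O2)cc(OC)c1O[C@@H]1COC(C)(C)O[C@@H]1c1ccc(OCc2ccccc2)cc1
A4 | alternative 2 | methyl 4-{(2S)-2-[4-({(4R,5R)-4-[4-(benzyloxy)phenyl]-2,2-dimethyl-1,3-dioxan-5-yl}oxy)-3,5-dimethoxyphenyl]-4-oxo-3,4-dihydro-2H-pyran-6-yl}-3-oxobutanoate | COC(=O)CC(=O)CC1=CC(=O)C[C@H](O1)c1cc(OC)c(O[C@@H]2COC(C)(C)O[C@@H]2c2ccc(OCc3ccccc3)cc2)c(OC)c1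
A5 | alternative 3 | (2S)-5,7-bis(benzyloxy)-2-[4-({(4R,5R)-4-[4-(benzyloxy)phenyl]-2,2-dimethyl-1,3-dioxan-5-yl}oxy)-3,5-dimethoxyphenyl]chroman-4-one | COc1cc([C@@H]2CC(=O)c3c(OCc4ccccc4)cc(OCc4ccccc4)cc3O2)cc(OC)c1O[C@@H]1COC(C)(C)O[C@@H]1c1ccc(OCc2ccccc2)cc1
A6 | alternative 3 | methyl (3S)-3-[4-({(4R,5R)-4-[4-(benzyloxy)phenyl]-2,2-dimethyl-1,3-dioxan-5-yl}oxy)-3,5-dimethoxyphenyl]-3-hydroxypropanoate | COC(=O)C[C@H](O)c1cc(OC)c(O[C@@H]2COC(C)(C)O[C@@H]2c2ccc(OCc3ccccc3)cc2)c(OC)c1
A7 | alternative 3 | 3,5-bis(benzyloxy)benzyne | C1#CC(OCc2ccccc2)=CC(OCc2ccccc2)=C1
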